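**Plan** (carotenoid numbering throughout: C1 = CMe2, C5 = methyl-bearing ring alkene carbon, C6 = stereocentre, C7 onward = chain; primed numbers = ψ half)

1. Chain cuts: C11=C12 and C11′=C12′ (two Wittig disconnections) give an ε-end C15 phosphonium salt, 2,7-dimethylocta-2,4,6-trienedial and a ψ-end C15 salt; the ε-C15 salt goes back through (R)-α-ionone to (R)-α-cyclocitral.
2. Ring cut: C1–C2 and C5–C6 together, a Diels–Alder disconnection into a 3-methylbut-2-enoyl unit (C1=C6–C7=O) and a penta-2,4-dien-2-yl unit (C2 to C5 with the C5 methyl).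
3. Enabling feature: C5 is both a diene terminus and the allylic end of the C4=C5 bond. Silicon on C5 therefore serves first as a tether through oxygen to C8 of a lactate-derived α′-oxy enone (temporary ring B: C5–Si–O–C8–C7–C6), and afterwards as an allylsilane whose protodesilylation puts the ring double bond at C4=C5 only.
4. Forward order: enone and dienylsilane are joined by Si–O; one intramolecular Diels–Alder step closes ring A (C1 to C6, with the quaternary C1) and ring B; ring B is dismantled (reduction, protodesilylation, glycol cleavage) to the aldehyde, which is extended to the C15 salt and joined last to a ψ-C25 aldehyde.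
5. Stereochemistry: C6, the only stereocentre of the target, is set in the cycloaddition by C8 from methyl lactate; the temporary centres C5, C7 and C8 are erased later; chain double bonds are E from a stabilised ylide or from equilibrated Wittig products.

Key step: step 5

Assumption: pent-1-en-3-yne (5) is taken as a purchasable enyne.
Remark: the spatial arrangement at C6 is the same from 11 to 23; its CIP letter is S in 11 and 12 (silicon on C5 outranks C7) and R from 13 on.

**Step 1**
Reactants: 1 methyl 2-hydroxypropanoate (methyl lactate, used as whichever enantiomer delivers the drawn C6 configuration in step 5)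
Product: 2 2-hydroxy-N-methoxy-N-methylpropanamide
Conditions: MeNH(OMe)·HCl, iPrMgCl (3 equiv), THF, −20 to 0 °C; aqueous work-up
Reagents that add atoms: N,O-dimethylhydroxylamine hydrochloride, CNOC.Cl
Why: Weinreb amidation: the chloromagnesium amide of N,O-dimethylhydroxylamine acylates on the ester while the free hydroxyl is carried as its magnesium alkoxide, and C8, which is not enolised, should keep its configuration.

**Step 2**
Reactants: 2 2-hydroxy-N-methoxy-N-methylpropanamide; 3 (2-methylprop-1-en-1-yl)magnesium bromide
Product: 4 2-hydroxy-5-methylhex-4-en-3-one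
Conditions: 3 (2.5 equiv), THF, 0 °C; aqueous work-up
Reagents that add atoms: none
Why: Grignard acylation through the Weinreb amide: one equivalent deprotonates the hydroxyl, the next adds once to give a chelated tetrahedral magnesium intermediate that collapses to the ketone only on quench, so over-addition and conjugate addition are avoided and C8 keeps its configuration.

**Step 3**
Reactants: 5 pent-1-en-3-yne
Product: 7 (2E)-2-iodopenta-2,4-diene, via dienylzirconocene chloride 6 (not isolated)
Conditions: Cp2Zr(H)Cl (1.0 equiv), THF, 20 °C; then I2, 0 °C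
Reagents that add atoms: iodine, II
Why: Hydrozirconation–iodination: syn addition of Zr–H to the conjugated triple bond should place zirconium on the methyl-bearing carbon distal to the vinyl group (trans to it), and iodinolysis with retention gives the E iodide.

**Step 4**
Reactants: 7 (2E)-2-iodopenta-2,4-diene; 4 2-hydroxy-5-methylhex-4-en-3-one
Product: 10 2-({dimethyl[(2E)-penta-2,4-dien-2-yl]silyl}oxy)-5-methylhex-4-en-3-one, via dienyllithium 8 (not isolated), via dienylchlorosilane 9 (not isolated)
Conditions: tBuLi (2.0 equiv), Et2O, −78 °C; Me2SiCl2 (4 equiv), −78 to 20 °C, excess Me2SiCl2 evaporated; then 4, imidazole, CH2Cl2, 0 °C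
Reagents that add atoms: dichlorodimethylsilane, C[Si](C)(Cl)Cl
Why: Lithium–iodine exchange with retention of alkene geometry, mono-silylation of the vinyllithium by excess Me2SiCl2 and O-silylation of the α-hydroxy ketone build the temporary silicon connection without touching C8.

**Step 5**
Reactants: 10 2-({dimethyl[(2E)-penta-2,4-dien-2-yl]silyl}oxy)-5-methylhex-4-en-3-one
Product: 11 (1S,6S)-1,2,2,4,7,7-hexamethyl-3-oxa-2-silabicyclo[4.4.0]dec-9-en-5-one (bicycle C1 = C5, C4 = C8, C5 = C7, C6 = C6, C7 = C1 in carotenoid numbering; cis-fused)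
Conditions: toluene (0.02 M), BHT (trace), 110 °C, sealed tube
Reagents that add atoms: none
Why: Mechanism: a concerted but asynchronous, normal-electron-demand intramolecular Diels–Alder reaction in which the ketone-activated C1=C6 bond of the 3-methylbut-2-enoyl group adds to C2 and C5 of the dienylsilane, bonding to the β-carbon C1 (new quaternary centre) running ahead of C5–C6 bonding. The closest known reaction types are the temporary silicon connection (silyl ether tethered) intramolecular Diels–Alder reaction and the cyclisation of 1,7,9-decatrien-3-ones, whose in-tether carbonyl lets them cyclise on mild heating. Ring A (cyclohexene, C1 to C6) closes by the [4+2] event itself, and ring B (six-membered 1,2-oxasilinan-5-one) closes as the fused ring at C5–C6 because the four-atom tether Si–O–C8–C7 reaches only the fused and not the bridged orientation, which fixes the regiochemistry. C6 is controlled by C8: the β,β-dimethyl enone is held s-cis by A(1,3) strain and the C8 methyl lies pseudo-equatorial near the plane of C7=O, so the tether oxygen and with it the diene sit on one face only, the lactate enantiomer being chosen so that this face leads to the 6R arrangement of the target; C5 (cis ring fusion expected from the endo transition state) is a temporary centre and either ring-fusion isomer converges in step 7. The step needs face selectivity (C8 in the chair-like ring B), site selectivity for C1=C6 (the only activated alkene) and enough reactivity to form the congested C1–C2 and C5–C6 bonds below the temperatures of 1,5-hydrogen shift or silyl migration, which the in-tether carbonyl and the outside position of silicon on the diene should provide. The silicon left on C5 makes the adduct an allylsilane, the handle that later fixes the C4=C5 double bond.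

**Step 6**
Reactants: 11 (1S,6S)-1,2,2,4,7,7-hexamethyl-3-oxa-2-silabicyclo[4.4.0]dec-9-en-5-one
Product: 12 (1S,6S)-1,2,2,4,7,7-hexamethyl-3-oxa-2-silabicyclo[4.4.0]dec-9-en-5-ol (both epimers at the carbinol carbon C7)
Conditions: NaBH4, CeCl3·7H2O, MeOH, −40 °C
Reagents that add atoms: none
Why: Luche-type borohydride reduction of the ring B ketone is fast when cold and only weakly basic, so C6 next to the carbonyl should not epimerise; the new carbinol centre C7 forms as a mixture, which is harmless because C7 becomes the formyl carbon in step 8.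

**Step 7**
Reactants: 12 (1S,6S)-1,2,2,4,7,7-hexamethyl-3-oxa-2-silabicyclo[4.4.0]dec-9-en-5-ol
Product: 13 1-[(1R)-2,6,6-trimethylcyclohex-2-en-1-yl]propane-1,2-diol (both C1 epimers of the propane chain)
Conditions: CF3CO2H (3 equiv), CH2Cl2, 0 °C; then K2CO3, MeOH, 20 °C
Reagents that add atoms: none
Why: SE2′ protodesilylation of the allylsilane: the proton adds at C3 anti to the C5–Si bond, the β-silyl cation at C4 sheds silicon, and the double bond is delivered only to C4=C5 (not C3=C4 or C5=C6); methanolysis then frees O8 from silicon and opens ring B, with C6 untouched.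

**Step 8**
Reactants: 13 1-[(1R)-2,6,6-trimethylcyclohex-2-en-1-yl]propane-1,2-diol
Product: 14 (1R)-2,6,6-trimethylcyclohex-2-ene-1-carbaldehyde ((R)-α-cyclocitral)
Conditions: NaIO4, THF/H2O (pH 7 phosphate buffer), 0 °C
Reagents that add atoms: none
Why: Periodate glycol cleavage (Malaprade reaction) under buffered neutral conditions excises C8 and its methyl as acetaldehyde and leaves the β,γ-unsaturated aldehyde without contact with acid or base that could enolise C6.

**Step 9**
Reactants: 14 (1R)-2,6,6-trimethylcyclohex-2-ene-1-carbaldehyde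
Product: 15 (3E)-4-[(1R)-2,6,6-trimethylcyclohex-2-en-1-yl]but-3-en-2-one ((R)-α-ionone)
Conditions: Ph3P=CHC(O)CH3, toluene, 80 °C
Reagents that add atoms: 1-(triphenylphosphoranylidene)propan-2-one, CC(=O)C=P(c1ccccc1)(c1ccccc1)c1ccccc1
Why: Wittig olefination with a stabilised ylide needs no added base, which protects the enolisable C6–H of 14, and stabilised ylides give the E enone.

**Step 10**
Reactants: 15 (3E)-4-[(1R)-2,6,6-trimethylcyclohex-2-en-1-yl]but-3-en-2-one
Product: 16 (1E)-3-methyl-1-[(1R)-2,6,6-trimethylcyclohex-2-en-1-yl]penta-1,4-dien-3-ol (both C3 epimers)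
Conditions: CH2=CHMgBr, THF, −20 to 0 °C; aqueous work-up
Reagents that add atoms: vinylmagnesium bromide, C=C[Mg]Br
Why: 1,2-Addition of the vinyl Grignard reagent to the enone carbonyl (the reaction used for vinyl-ionols) gives the tertiary bis-allylic alcohol; the carbinol centre forms as both epimers, which is irrelevant because it becomes sp2 in step 11.

**Step 11**
Reactants: 16 (1E)-3-methyl-1-[(1R)-2,6,6-trimethylcyclohex-2-en-1-yl]penta-1,4-dien-3-ol
Product: 17 [(2E,4E)-3-methyl-5-[(1R)-2,6,6-trimethylcyclohex-2-en-1-yl]penta-2,4-dien-1-yl]triphenylphosphonium bromide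
Conditions: PPh3·HBr, MeOH, 20 °C; crystallisation
Reagents that add atoms: triphenylphosphine hydrobromide, [Br-].[PH+](c1ccccc1)(c1ccccc1)c1ccccc1
Why: Phosphonium salt formation with allylic transposition: HBr ionises the tertiary bis-allylic alcohol and PPh3 captures the pentadienyl cation at its primary terminus (SN1′), giving the conjugated salt with the 9E double bond as the favoured, crystallisable isomer, while the short contact with acid should leave the ring double bond and C6 in place.

**Step 12**
Reactants: 18 (3E,5E)-6,10-dimethylundeca-3,5,9-trien-2-one (pseudoionone)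
Product: 19 (4E,6E)-3,7,11-trimethyldodeca-1,4,6,10-tetraen-3-ol (racemic)
Conditions: CH2=CHMgBr, THF, −20 to 0 °C; aqueous work-up
Reagents that add atoms: vinylmagnesium bromide, C=C[Mg]Br
Why: 1,2-Addition of the vinyl Grignard reagent to the dienone carbonyl, as in step 10; the carbinol centre is racemic and is lost in step 13.

**Step 13**
Reactants: 19 (4E,6E)-3,7,11-trimethyldodeca-1,4,6,10-tetraen-3-ol
Product: 20 [(2E,4E,6E)-3,7,11-trimethyldodeca-2,4,6,10-tetraen-1-yl]triphenylphosphonium bromide
Conditions: PPh3·HBr, MeOH, 20 °C; crystallisation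
Reagents that add atoms: triphenylphosphine hydrobromide, [Br-].[PH+](c1ccccc1)(c1ccccc1)c1ccccc1
Why: The same SN1′ phosphonium salt formation as in step 11, here on the ψ-end alcohol, should give the all-E conjugated salt after crystallisation.

**Step 14**
Reactants: 20 [(2E,4E,6E)-3,7,11-trimethyldodeca-2,4,6,10-tetraen-1-yl]triphenylphosphonium bromide; 21 (2E,4E,6E)-2,7-dimethylocta-2,4,6-trienedial
Product: 22 (2E,4E,6E,8E,10E,12E,14E)-2,7,11,15,19-pentamethylicosa-2,4,6,8,10,12,14,18-octaenal (12′-apo-ψ-caroten-12′-al)
Conditions: 21 (3 equiv), NaOMe, CH2Cl2/MeOH, 0 to 20 °C; crystallisation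
Reagents that add atoms: none
Why: Wittig olefination of a polyenyl ylide with an excess of the symmetrical dialdehyde, which favours mono-condensation; the new C11′=C12′ bond forms as an E/Z mixture that crystallisation and thermal equilibration should turn into the all-E aldehyde.

**Step 15**
Reactants: 17 [(2E,4E)-3-methyl-5-[(1R)-2,6,6-trimethylcyclohex-2-en-1-yl]penta-2,4-dien-1-yl]triphenylphosphonium bromide; 22 12′-apo-ψ-caroten-12′-al
Product: 23 (6R)-ε,ψ-carotene (δ-carotene, CNP0405345.1)
Conditions: NaOMe, CH2Cl2/MeOH, 20 °C; then heptane, reflux, crystallisation (argon, dark)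
Reagents that add atoms: none
Why: Convergent Wittig olefination that forms C11=C12 and joins the C15 and C25 halves; methoxide does not touch the non-acidic C6–H, and heating should equilibrate the Z isomers of the new double bond to the all-E polyene, which crystallises.

**Compound list**

1 | methyl 2-hydroxypropanoate (one enantiomer; stereochemistry of the lactate centre C8 not shown here or in 2, 4, 10 to 13, F4 and F5) | CC(O)C(=O)OC | starting material
2 | 2-hydroxy-N-methoxy-N-methylpropanamide | CC(O)C(=O)N(C)OC | intermediate
3 | (2-methylprop-1-en-1-yl)magnesium bromide | CC(C)=C[Mg]Br | starting material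
4 | 2-hydroxy-5-methylhex-4-en-3-one | CC(O)C(=O)C=C(C)C | intermediate
5 | pent-1-en-3-yne | C=CC#CC | starting material
6 | chloridobis(η5-cyclopentadienyl)[(2E)-penta-2,4-dien-2-yl]zirconium (Zr trans to vinyl) | Cl[Zr](C1C=CC=C1)(C1C=CC=C1)/C(C)=C/C=C | intermediate (not isolated)
7 | (2E)-2-iodopenta-2,4-diene | I/C(C)=C/C=C | intermediate
8 | (2Z)-penta-2,4-dien-2-yllithium (Li trans to vinyl) | [Li]/C(C)=C/C=C | intermediate (not isolated)
9 | chloro(dimethyl)[(2E)-penta-2,4-dien-2-yl]silane | C[Si](C)(Cl)/C(C)=C/C=C | intermediate (not isolated)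
10 | 2-({dimethyl[(2E)-penta-2,4-dien-2-yl]silyl}oxy)-5-methylhex-4-en-3-one | CC(O[Si](C)(C)/C(C)=C/C=C)C(=O)C=C(C)C | intermediate
11 | (1S,6S)-1,2,2,4,7,7-hexamethyl-3-oxa-2-silabicyclo[4.4.0]dec-9-en-5-one | O=C1C(C)O[Si](C)(C)[C@@]2(C)C=CCC(C)(C)[C@@H]12 | intermediate
12 | (1S,6S)-1,2,2,4,7,7-hexamethyl-3-oxa-2-silabicyclo[4.4.0]dec-9-en-5-ol, carbinol epimers | OC1C(C)O[Si](C)(C)[C@@]2(C)C=CCC(C)(C)[C@@H]12 | intermediate
13 | 1-[(1R)-2,6,6-trimethylcyclohex-2-en-1-yl]propane-1,2-diol, C1 epimers | CC(O)C(O)[C@H]1C(C)=CCCC1(C)C | intermediate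
14 | (1R)-2,6,6-trimethylcyclohex-2-ene-1-carbaldehyde | O=C[C@H]1C(C)=CCCC1(C)C | intermediate
15 | (3E)-4-[(1R)-2,6,6-trimethylcyclohex-2-en-1-yl]but-3-en-2-one | CC(=O)/C=C/[C@H]1C(C)=CCCC1(C)C | intermediate
16 | (1E)-3-methyl-1-[(1R)-2,6,6-trimethylcyclohex-2-en-1-yl]penta-1,4-dien-3-ol, C3 epimers | C=CC(C)(O)/C=C/[C@H]1C(C)=CCCC1(C)C | intermediate
17 | [(2E,4E)-3-methyl-5-[(1R)-2,6,6-trimethylcyclohex-2-en-1-yl]penta-2,4-dien-1-yl]triphenylphosphonium bromide | [Br-].C(/C=C(C)/C=C/[C@H]1C(C)=CCCC1(C)C)[P+](c1ccccc1)(c1ccccc1)c1ccccc1 | intermediate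
18 | (3E,5E)-6,10-dimethylundeca-3,5,9-trien-2-one | CC(C)=CCC/C(C)=C/C=C/C(C)=O | starting material
19 | (4E,6E)-3,7,11-trimethyldodeca-1,4,6,10-tetraen-3-ol, racemic | CC(C)=CCC/C(C)=C/C=C/C(C)(O)C=C | intermediate
20 | [(2E,4E,6E)-3,7,11-trimethyldodeca-2,4,6,10-tetraen-1-yl]triphenylphosphonium bromide | [Br-].CC(C)=CCC/C(C)=C/C=C/C(C)=C/C[P+](c1ccccc1)(c1ccccc1)c1ccccc1 | intermediate
21 | (2E,4E,6E)-2,7-dimethylocta-2,4,6-trienedial | O=C/C(C)=C/C=C/C=C(C)/C=O | starting material
22 | (2E,4E,6E,8E,10E,12E,14E)-2,7,11,15,19-pentamethylicosa-2,4,6,8,10,12,14,18-octaenal | O=C/C(C)=C/C=C/C=C(C)/C=C/C=C(C)/C=C/C=C(C)/CCC=C(C)C | intermediate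
23 | (6R)-ε,ψ-carotene | CC(C)=CCC/C(C)=C/C=C/C(C)=C/C=C/C(C)=C/C=C/C=C(C)/C=C/C=C(C)/C=C/[C@H]1C(C)=CCCC1(C)C | target

**Totals**

Total step count: 15. Longest linear sequence: 11 steps (1, 2, 4, 5, 6, 7, 8, 9, 10, 11, 15).

**Steps most likely to fail**

1. Step 5. The cycloaddition may be too slow, because both new bonds join congested carbons (quaternary C1, fully substituted C5 with an inside methyl on the diene), or the face selection by C8 may be incomplete. Fallback, which gives up the cycloaddition: setting out from pseudoionone 18, cyclisation with 85 % H3PO4 gives racemic α-ionone F1. Condensation with (1R,2S,5R)-menthyl carbazate gives two diastereomeric hydrazones; the menthyl carbazate hydrazone of (R)-α-ionone F2 is separated by fractional crystallisation from the hydrazone of (S)-α-ionone F3. Mild aqueous acidic hydrazone cleavage of F2 releases (R)-α-ionone 15, where the route is rejoined.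

2. Step 7. Protodesilylation of the alkoxy-substituted allylsilane may lag behind acid-promoted migration of the new ring double bond towards C5=C6. Fallback: setting out from 12, MeLi opens the Si–O bond of ring B to give the allyl(trimethyl)silane diol F4. This trialkylallylsilane is more nucleophilic and should undergo SE2′ protodesilylation with a catalytic sulfonic acid in methanol at or below 20 °C, returning to diol 13.

3. Step 9. Configurational purity at C6 may erode through enolisation of the β,γ-unsaturated aldehyde 14 before or during olefination. Fallback that avoids any carbonyl next to C6: setting out from 13, thiocarbonyldiimidazole gives the cyclic thionocarbonate F5. Corey–Winter fragmentation with 1,3-dimethyl-2-phenyl-1,3,2-diazaphospholidine gives the propenylcyclohexene F6. Cross-metathesis of F6 with but-3-en-2-one (second-generation Hoveyda–Grubbs catalyst, CH2Cl2, 40 °C) gives the E enone 15.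

**Further compounds**

F1 | step 5 | racemic (3E)-4-(2,6,6-trimethylcyclohex-2-en-1-yl)but-3-en-2-one | CC(=O)/C=C/C1C(C)=CCCC1(C)C
F2 | step 5 | (1R,2S,5R)-menthyl carbazate hydrazone of (R)-α-ionone | CC(C)[C@@H]1CC[C@@H](C)C[C@H]1OC(=O)NN=C(C)/C=C/[C@H]2C(C)=CCCC2(C)C
F3 | step 5 | (1R,2S,5R)-menthyl carbazate hydrazone of (S)-α-ionone | CC(C)[C@@H]1CC[C@@H](C)C[C@H]1OC(=O)NN=C(C)/C=C/[C@@H]2C(C)=CCCC2(C)C
F4 | step 7 | 1-[(1S,2S)-2,6,6-trimethyl-2-(trimethylsilyl)cyclohex-3-en-1-yl]propane-1,2-diol, C1 epimers | CC(O)C(O)[C@@H]1C(C)(C)CC=C[C@]1(C)[Si](C)(C)C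
F5 | step 9 | 5-methyl-4-[(1R)-2,6,6-trimethylcyclohex-2-en-1-yl]-1,3-dioxolane-2-thione, C4 epimers | CC1OC(=S)OC1[C@H]2C(C)=CCCC2(C)C
F6 | step 9 | (6R)-1,5,5-trimethyl-6-(prop-1-en-1-yl)cyclohex-1-ene, E/Z mixture | CC=C[C@H]1C(C)=CCCC1(C)C
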